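## Analysis of the target

Target 22 is a bibenzyl. Ring A and ring B are joined by a CH2CH2 bridge, and three 4-hydroxybenzyl groups sit at C2 and C6 of ring A and at C4' of ring B. Ring A is pentasubstituted (C1 bridge, C2 benzyl, C3 OH, C4 H, C5 OMe, C6 benzyl); ring B is a 1,3,4-trisubstituted phenol (C1' bridge, C3' OH, C4' benzyl). There is no stereocentre and no stereogenic double bond, so every problem is one of regiochemistry. Apart from the O-methyl group, ring A is symmetric about the C1–C4 axis, so the only task of differentiation is to tell O3 from O5. The five free phenols, several of them ortho or para to a diarylmethane CH2, make the final compound prone to oxidation; they are therefore carried as benzyl ethers and freed last, and the diarylmethane C–C bonds are inert to hydrogenolysis. The hard part is ring A: three contiguous carbon substituents (C6, C1, C2) between two oxygens, a pattern that electrophilic benzylation of a 5-alkylresorcinol does not deliver cleanly, because the doubly activated C4 must stay free. The strategy rests on reading ring A as a polyketide resorcinol: C1, C3 and C5 are the carbonyl carbons of one poly-beta-carbonyl chain (C1 with the side chain, C3 and C5 with the meta oxygens), and C2, C4 and C6 are its methylene carbons. The two benzyl groups sit on the methylene carbons C2 and C6, where enolate chemistry can place them before the ring exists.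

## Retrosynthetic reasoning

**22 from 21.** No skeletal bond is cut in the last step. The bridge is taken back to an (E)-alkene and four phenols to benzyl ethers, giving stilbene 21. One hydrogenation then saturates the alkene and frees all four phenols. The alkene is there on purpose: it lets the C1 side chain arrive as a cinnamoyl unit, so the C1 carbonyl has no sp3 C–H on its outer side.

**21 from 19 (ring A, bond C6–C1).** Ring A is opened at C6–C1 by a retro-aldol cut, leading to the open chain 19. In 19, C1 is the cinnamoyl ketone, C3 a ketone, C5 a methyl enol ether, and C2 and C6 already carry their benzyl groups. This bond is chosen because its two ends are a carbonyl carbon and the gamma carbon of a beta-methoxy enone, that is, an acceptor and a latent donor held six atoms apart. The gain is that the ring and all five substituents come from one acyclic compound, and that O5 (enol ether) and O3 (ketone) are already different. The forward reaction has to make C6 nucleophilic, add it to C1, lose water and aromatize. A point to respect: the C2 methine between the C1 and C3 carbonyls is the most acidic position of 19. Base therefore rests as the C1–C2–C3 diketonate, and the closure runs through the small share of material that is deprotonated at C6. Equilibrating alkoxide conditions are chosen, under which O-cyclizations are reversible and only aromatization is not.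

**19 from 7 and 17 (bond C1–C2).** The chain is cut between C1 and C2 by a Claisen-type disconnection. One half is the kinetic enolate 18 of methoxy enone 7, which holds C2 to C6 with both benzyl groups. The other half is cinnamoyl chloride 17, which holds C1, the future bridge and all of ring B. The cut is convergent, and the alpha' methylene of 7 is the site that an amide base deprotonates kinetically.

**7 from 6.** The enol ether is traced to the symmetric diketone 6. Because 6 is symmetric, O-methylation can give only one constitutional isomer, so the O3/O5 differentiation costs nothing.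

**6 from 1 and 2.** The two CH2–CH2 bonds next to the aryl groups are cut. Each arises by alkylating a terminal carbon of a 1,3-diketone dianion with benzylic bromide 2: first dianion 3 of acetylacetone 1 to give 4, then dianion 5 of 4 to give 6. All five chain carbons C2–C6 thus come from 1.

**17 from 16, 14 and 15.** The acid chloride comes from cinnamic acid 16. Its alkene–aryl bond is cut by a Heck disconnection to aryl bromide 14 and acrylic acid 15, which gives the free acid directly and avoids an ester hydrolysis.

**14 from 13, 10, 11, 8 and 9.** The diarylmethane CH2 of ring B is traced to the carbinol 13 (ionic deoxygenation). Carbinol 13 is cut at the aryl–carbinol bond to aldehyde 10 and aryl Grignard reagent 12, made from bromide 11. Aldehyde 10 is the benzyl ether of the commercial 8, formed with 9. The 1,3,4-pattern of ring B is bought with 8.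

## Alternatives that were turned down

**Alternative 1: ring B from an acylpyrone cycloaddition.**
- Disconnection: ring B is cut at C1'–C2' and C3'–C4'.
- Forward key step: the ring-A-bearing 3-aroyl-2-pyrone A1 reacts with 1,1-dimethoxyethene A2 in an inverse-electron-demand Diels–Alder reaction. Decarboxylative cycloreversion of the bridged lactone and beta-elimination of one alkoxy group then leave the ortho-methoxy benzophenone A3.
- For it: the polarity of both partners fixes the regiochemistry, the conditions are thermal and neutral, and no labile polycarbonyl compound is handled. On regiochemical certainty it is stronger than the aldol folding.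
- Against it: it builds the easy ring, whose pattern is available in 8, and needs the crowded ring A already complete inside A1. A3 also carries a diaryl ketone that must be reduced to CH2, and a second aryl methyl ether on ring B that must be cleaved while the ring A methyl ether stays. Chelation-assisted demethylation ortho to the ketone could do this, but several steps follow the key step.
- Comparison: the chosen route is less certain in its ring-forming step, but it makes ring A with every substituent in one operation and is shorter.

**Alternative 2: twofold benzylic cross-coupling on ring A.**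
- Disconnection: the two CH2–aryl bonds of the ring A benzyl groups.
- Forward key step: the bis(benzylic carbonate) A4 couples twice with 4-(benzyloxy)phenylboronic acid A5 under palladium catalysis (benzylic Suzuki–Miyaura reaction) to give the penta-O-benzyl target A6. No ring is formed.
- For it: it uses the near-symmetry of ring A, sets both benzyl groups at once by a well-behaved catalytic reaction, and A6 is one hydrogenolysis from the target. In convergence and in the reliability of the bond-forming event it is stronger than the chosen route.
- Against it: A4 needs ring A with hydroxymethyl groups at C2 and C6 on both sides of the bridge, with O3 and O5 already differentiated and C4 free. A first formylation deactivates the ring for the second, and directed metalation goes to C4 between the oxygens, so A4 needs a long stepwise build. Each carbonate is ortho,ortho-disubstituted and ortho/para to oxygen, so ionization and reduction compete with transmetalation, and both couplings must succeed.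
- Comparison: the chosen route places the same benzyl groups by enolate alkylation on an open chain, where crowding does not yet exist.

**Alternative 3: ring B from a silyloxydiene and an acetylene equivalent.**
- Disconnection: ring B is cut at C4'–C5' and C6'–C1'.
- Forward key step: the 2-silyloxy-1,3-diene A7 (Z at the enol ether bond, E at the other) adds to (E)-1,2-bis(phenylsulfonyl)ethene A8 in a Diels–Alder reaction. Base then removes both sulfonyl groups as sulfinate, and the ring aromatizes to silyl ether A9.
- For it: the dienophile is symmetric, so there is no regiochemical question, and the C3' oxygen arrives protected orthogonally to the benzyl ethers. The pericyclic step is more predictable than the aldol folding.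
- Against it: it again makes ring B and presupposes ring A. A7 must be formed by regioselective cross-conjugated enolization with control of enol ether geometry, because the isomer with the benzylic terminus turned inward cannot reach the s-cis conformation. A7 is hydrolytically labile, and two sulfonyl groups are carried only to be discarded.
- Comparison: the chosen route answers the real difficulty of the molecule, ring A, and reaches the target in fewer steps.

Key step: step 10

## Route

Remark on the chemistry: ring A locants C1–C6 are used for 19–22 (chain C3, C4, C5, C6, C7, C8 of 19 are ring C1, C2, C3, C4, C5, C6). It is assumed that 19 reacts as the diketo tautomer drawn; it is racemic at C2, and this labile centre disappears on aromatization. LDA is used as the commercial solution.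

Step 1
Reactants: 1 acetylacetone; 2 4-(benzyloxy)benzyl bromide
Product: 4 6-[4-(benzyloxy)phenyl]hexane-2,4-dione, via acetylacetone dilithium dianion 3 (not isolated)
Conditions: LDA (2.1 equiv), THF, −78 → 0 °C; then 2 (0.95 equiv), 0 °C → rt; cold 1 M HCl
Reagents that add atoms: none
Why: Alkylation of a 1,3-diketone dianion: the second deprotonation creates the more basic terminal carbanion, which alone reacts with the benzylic bromide, so C-alkylation occurs at the methyl carbon and stops after one benzyl group.

Step 2
Reactants: 4 6-[4-(benzyloxy)phenyl]hexane-2,4-dione; 2 4-(benzyloxy)benzyl bromide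
Product: 6 1,7-bis[4-(benzyloxy)phenyl]heptane-3,5-dione, via terminal dilithium dianion 5 (not isolated)
Conditions: LDA (2.1 equiv), THF, −78 → 0 °C; then 2 (1.0 equiv), 0 °C → rt; cold 1 M HCl
Reagents that add atoms: none
Why: Second dianion alkylation: in the monoanion of an unsymmetrical 1,3-diketone the methyl group is deprotonated in preference to the internal methylene, so the new benzyl group should go to the remaining terminal carbon and give the symmetric diketone.

Step 3
Reactants: 6 1,7-bis[4-(benzyloxy)phenyl]heptane-3,5-dione
Product: 7 (E)-1,7-bis[4-(benzyloxy)phenyl]-5-methoxyhept-4-en-3-one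
Conditions: HC(OMe)3 (3 equiv), p-TsOH·H2O (5 mol %), MeOH–CH2Cl2, rt; Et3N quench
Reagents that add atoms: trimethyl orthoformate, COC(OC)OC
Why: Acid-catalysed ketalization and loss of methanol (enol ether formation from a 1,3-diketone, the orthoformate removing water) gives the vinylogous ester; 6 is symmetric, so only one constitutional isomer can form, and the conjugated (E) isomer is the thermodynamic one under these equilibrating conditions.

Step 4
Reactants: 8 4-bromo-2-hydroxybenzaldehyde; 9 benzyl bromide
Product: 10 2-(benzyloxy)-4-bromobenzaldehyde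
Conditions: 9 (1.1 equiv), K2CO3 (1.5 equiv), DMF, rt → 50 °C
Reagents that add atoms: none
Why: Williamson ether synthesis on an acidic ortho-formyl phenol; the aldehyde and the aryl bromide are inert to carbonate.

Step 5
Reactants: 10 2-(benzyloxy)-4-bromobenzaldehyde; 11 1-(benzyloxy)-4-bromobenzene
Product: 13 rac-[2-(benzyloxy)-4-bromophenyl][4-(benzyloxy)phenyl]methanol, via 4-(benzyloxy)phenylmagnesium bromide 12 (not isolated)
Conditions: 11 (1.2 equiv), Mg, I2 (cat.), THF, reflux; then 10, 0 °C; sat. aq NH4Cl
Reagents that add atoms: none
Why: Grignard addition to an aryl aldehyde; addition to the aldehyde is much faster than halogen–magnesium exchange at the aryl bromide of 10, and the new carbinol centre is racemic and is removed in step 6.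

Step 6
Reactants: 13 rac-[2-(benzyloxy)-4-bromophenyl][4-(benzyloxy)phenyl]methanol
Product: 14 2-(benzyloxy)-1-[4-(benzyloxy)benzyl]-4-bromobenzene
Conditions: Et3SiH (3 equiv), TFA (5 equiv), CH2Cl2, 0 °C
Reagents that add atoms: none
Why: Ionic hydrogenation: the carbinol ionizes readily to a diaryl cation stabilized by a para and an ortho alkoxy group, and excess silane traps it by hydride transfer before it can alkylate another arene; aryl benzyl ethers and the aryl bromide tolerate cold TFA.

Step 7
Reactants: 14 2-(benzyloxy)-1-[4-(benzyloxy)benzyl]-4-bromobenzene; 15 acrylic acid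
Product: 16 (E)-3-{3-(benzyloxy)-4-[4-(benzyloxy)benzyl]phenyl}prop-2-enoic acid
Conditions: 15 (1.5 equiv), Pd(OAc)2 (3 mol %), P(o-tol)3 (6 mol %), Et3N (3 equiv), DMF, 100 °C; 1 M HCl
Reagents that add atoms: none
Why: Heck reaction: oxidative addition of the aryl bromide to zerovalent palladium formed in situ from Pd(OAc)2, syn insertion of the acrylate and syn beta-hydride elimination give the (E)-cinnamic acid directly.

Step 8
Reactants: 16 (E)-3-{3-(benzyloxy)-4-[4-(benzyloxy)benzyl]phenyl}prop-2-enoic acid
Product: 17 (E)-3-{3-(benzyloxy)-4-[4-(benzyloxy)benzyl]phenyl}prop-2-enoyl chloride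
Conditions: (COCl)2 (1.5 equiv), DMF (cat.), CH2Cl2, 0 °C → rt; evaporate, use crude
Reagents that add atoms: oxalyl chloride, ClC(=O)C(Cl)=O
Why: DMF-catalysed acid chloride formation through the chloroiminium salt; the by-products are gases and the alkene geometry is untouched.

Step 9
Reactants: 7 (E)-1,7-bis[4-(benzyloxy)phenyl]-5-methoxyhept-4-en-3-one; 17 (E)-3-{3-(benzyloxy)-4-[4-(benzyloxy)benzyl]phenyl}prop-2-enoyl chloride
Product: 19 (1E,6E)-1-{3-(benzyloxy)-4-[4-(benzyloxy)benzyl]phenyl}-4-[4-(benzyloxy)benzyl]-9-[4-(benzyloxy)phenyl]-7-methoxynona-1,6-diene-3,5-dione (racemic at C4 of the chain), via kinetic lithium enolate 18 (not isolated)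
Conditions: 7 (2.2 equiv), LDA (2.2 equiv), THF, −78 °C; then 17 (1.0 equiv) in THF, −78 °C; AcOH (2.5 equiv) in THF at −78 °C, then pH 7 buffer; chromatography on Et3N-deactivated silica
Reagents that add atoms: none
Why: Kinetic deprotonation of a beta-alkoxy enone by an amide base takes the alpha' proton (the regiochemistry of the Stork–Danheiser sequence), and the cross-conjugated enolate is C-acylated by the acid chloride at its carbonyl carbon (Claisen-type acylation). The second equivalent of 18 deprotonates the more acidic product, which protects it from further acylation and returns one equivalent of 7 for recovery; the cold, non-acidic quench avoids O-cyclization of 19.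

Step 10
Reactants: 19 (1E,6E)-1-{3-(benzyloxy)-4-[4-(benzyloxy)benzyl]phenyl}-4-[4-(benzyloxy)benzyl]-9-[4-(benzyloxy)phenyl]-7-methoxynona-1,6-diene-3,5-dione
Product: 21 2,4-bis[4-(benzyloxy)benzyl]-3-{(E)-2-[3-(benzyloxy)-4-(4-(benzyloxy)benzyl)phenyl]ethenyl}-5-methoxyphenol, via cyclic aldol adduct 20 (not isolated)
Conditions: NaOMe (3 equiv), MeOH–THF (2:1), 0.02 M, argon, rt → 55 °C; then cold 1 M HCl to pH 5
Reagents that add atoms: none
Why: Methoxide first removes the C2–H between the two ketones, so the resting state is the sodium diketonate; by proton exchange in the protic medium a small share of the material is deprotonated at C6 to the extended dienolate of the beta-methoxy enone (O3–C3=C4–C5(OMe)=C6), whose gamma carbon C6 adds to the cinnamoyl carbonyl C1 to give 20. Ring A closes in the 6-(enolendo)-exo-trig mode, with the C5=C6 enolate bond inside the new ring and the C1 oxygen outside. E1cB loss of hydroxide across C1–C2 and a proton shift from C6 to O3 then give the phenolate, and this aromatization is the only irreversible event, so it drains all the equilibria. The closest known reaction type is the base-mediated aldol cyclization of 3,5,7-triketones and their enol ethers to resorcinols, the laboratory form of stilbene-synthase folding, run here as a vinylogous aldol condensation. No stereocentre is created: the three sp3 centres of 20 and the C2 centre of 19 all become arene carbons. The step needs C–C closure to win over O-closure: attack of the diketonate oxygen on C5 with loss of methoxide (4-pyranone formation) and oxa-Michael addition to the styryl enone are both reversible in NaOMe/MeOH, because methoxide reopens the pyranone and the oxa-Michael adduct reverts by E1cB, and methoxide exchange at C5 is degenerate. The substrate fixes the regiochemistry: C5 is an enol ether carbon and cannot act as aldol acceptor, the cinnamoyl end has no sp3 C–H beyond C1 and so offers no second folding mode, and O5 enters the ring already methylated while the C3 carbonyl becomes the free hydroxyl.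

Step 11
Reactants: 21 2,4-bis[4-(benzyloxy)benzyl]-3-{(E)-2-[3-(benzyloxy)-4-(4-(benzyloxy)benzyl)phenyl]ethenyl}-5-methoxyphenol
Product: 22 3-{2-[3-hydroxy-4-(4-hydroxybenzyl)phenyl]ethyl}-2,4-bis(4-hydroxybenzyl)-5-methoxyphenol (CNP0207338.0)
Conditions: H2 (1 atm), Pd/C (10 wt % Pd), EtOAc–MeOH (1:1), rt; filtration and concentration under argon
Reagents that add atoms: none
Why: Catalytic hydrogenation saturates the stilbene double bond, and hydrogenolysis cleaves the four aryl benzyl ethers in the same operation; the aryl methyl ether, the diarylmethane C–C bonds and the arenes are inert at 1 atm.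

## Compound list

1 | acetylacetone (pentane-2,4-dione) | CC(=O)CC(C)=O | starting material
2 | 4-(benzyloxy)benzyl bromide | BrCc1ccc(OCc2ccccc2)cc1 | starting material
3 | dilithium dianion of acetylacetone (terminal carbon and C3 deprotonated) | [Li+].[Li+].C=C([O-])C=C(C)[O-] | intermediate (not isolated)
4 | 6-[4-(benzyloxy)phenyl]hexane-2,4-dione | CC(=O)CC(=O)CCc1ccc(OCc2ccccc2)cc1 | intermediate
5 | dilithium dianion of 4 (methyl carbon and C3 deprotonated) | [Li+].[Li+].C=C([O-])C=C([O-])CCc1ccc(OCc2ccccc2)cc1 | intermediate (not isolated)
6 | 1,7-bis[4-(benzyloxy)phenyl]heptane-3,5-dione | O=C(CCc1ccc(OCc2ccccc2)cc1)CC(=O)CCc1ccc(OCc2ccccc2)cc1 | intermediate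
7 | (E)-1,7-bis[4-(benzyloxy)phenyl]-5-methoxyhept-4-en-3-one | CO/C(CCc1ccc(OCc2ccccc2)cc1)=C/C(=O)CCc1ccc(OCc2ccccc2)cc1 | intermediate
8 | 4-bromo-2-hydroxybenzaldehyde | O=Cc1ccc(Br)cc1O | starting material
9 | benzyl bromide | BrCc1ccccc1 | starting material
10 | 2-(benzyloxy)-4-bromobenzaldehyde | O=Cc1ccc(Br)cc1OCc1ccccc1 | intermediate
11 | 1-(benzyloxy)-4-bromobenzene | Brc1ccc(OCc2ccccc2)cc1 | starting material
12 | 4-(benzyloxy)phenylmagnesium bromide | Br[Mg]c1ccc(OCc2ccccc2)cc1 | intermediate (not isolated)
13 | rac-[2-(benzyloxy)-4-bromophenyl][4-(benzyloxy)phenyl]methanol | OC(c1ccc(OCc2ccccc2)cc1)c1ccc(Br)cc1OCc1ccccc1 | intermediate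
14 | 2-(benzyloxy)-1-[4-(benzyloxy)benzyl]-4-bromobenzene | Brc1ccc(Cc2ccc(OCc3ccccc3)cc2)c(OCc2ccccc2)c1 | intermediate
15 | acrylic acid | C=CC(=O)O | starting material
16 | (E)-3-{3-(benzyloxy)-4-[4-(benzyloxy)benzyl]phenyl}prop-2-enoic acid | OC(=O)/C=C/c1ccc(Cc2ccc(OCc3ccccc3)cc2)c(OCc2ccccc2)c1 | intermediate
17 | (E)-3-{3-(benzyloxy)-4-[4-(benzyloxy)benzyl]phenyl}prop-2-enoyl chloride | O=C(Cl)/C=C/c1ccc(Cc2ccc(OCc3ccccc3)cc2)c(OCc2ccccc2)c1 | intermediate
18 | lithium alpha'-enolate of 7 (geometry of the enolate double bond not controlled and without consequence) | [Li+].CO/C(CCc1ccc(OCc2ccccc2)cc1)=C/C([O-])=CCc1ccc(OCc2ccccc2)cc1 | intermediate (not isolated)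
19 | (1E,6E)-1-{3-(benzyloxy)-4-[4-(benzyloxy)benzyl]phenyl}-4-[4-(benzyloxy)benzyl]-9-[4-(benzyloxy)phenyl]-7-methoxynona-1,6-diene-3,5-dione (racemic) | CO/C(CCc1ccc(OCc2ccccc2)cc1)=C/C(=O)C(Cc1ccc(OCc2ccccc2)cc1)C(=O)/C=C/c1ccc(Cc2ccc(OCc3ccccc3)cc2)c(OCc2ccccc2)c1 | intermediate
20 | 4,6-bis[4-(benzyloxy)benzyl]-5-{(E)-2-[3-(benzyloxy)-4-(4-(benzyloxy)benzyl)phenyl]ethenyl}-5-hydroxy-3-methoxycyclohex-2-en-1-one (mixture of diastereomers, all three centres lost on aromatization) | COC1=CC(=O)C(Cc2ccc(OCc3ccccc3)cc2)C(O)(/C=C/c2ccc(Cc3ccc(OCc4ccccc4)cc3)c(OCc3ccccc3)c2)C1Cc1ccc(OCc2ccccc2)cc1 | intermediate (not isolated)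
21 | 2,4-bis[4-(benzyloxy)benzyl]-3-{(E)-2-[3-(benzyloxy)-4-(4-(benzyloxy)benzyl)phenyl]ethenyl}-5-methoxyphenol | COc1cc(O)c(Cc2ccc(OCc3ccccc3)cc2)c(/C=C/c2ccc(Cc3ccc(OCc4ccccc4)cc3)c(OCc3ccccc3)c2)c1Cc1ccc(OCc2ccccc2)cc1 | intermediate
22 | 3-{2-[3-hydroxy-4-(4-hydroxybenzyl)phenyl]ethyl}-2,4-bis(4-hydroxybenzyl)-5-methoxyphenol (no stereocentres) | COc1cc(O)c(Cc2ccc(O)cc2)c(CCc2ccc(Cc3ccc(O)cc3)c(O)c2)c1Cc1ccc(O)cc1 | target

## Step count and risk

Total step count: 11. Longest linear sequence: 8 steps (steps 4–8, then 9–11, from 8). The other branch (steps 1–3, from 1) joins at step 9.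

**Step 10 (key step).** What may go wrong is stalling of the closure. Prior enolization at C2 turns the C1 carbonyl into part of a diketonate and lowers its electrophilicity. Retro-Claisen cleavage of the cinnamoyl group by methoxide, or build-up of the O-cyclized material, could then overtake aromatization.

Fallback, from 19 back to 21: 19 is deliberately O-cyclized with p-TsOH in toluene at 60 °C, with loss of the enol ether methanol, to 3-[4-(benzyloxy)benzyl]-6-{2-[4-(benzyloxy)phenyl]ethyl}-2-{(E)-2-[3-(benzyloxy)-4-(4-(benzyloxy)benzyl)phenyl]ethenyl}-4H-pyran-4-one F1. Aqueous KOH in ethanol then opens F1 to the free triketone polyanion, which undergoes the classical triketone-to-resorcinol aldol aromatization in the only folding mode available and gives 4,6-bis[4-(benzyloxy)benzyl]-5-{(E)-2-[3-(benzyloxy)-4-(4-(benzyloxy)benzyl)phenyl]ethenyl}benzene-1,3-diol F2. Because the two benzyl groups are identical, the two hydroxyls of F2 are equivalent. Mono-O-methylation with MeI (1 equiv) and K2CO3 in acetone, with recycling of unreacted F2, returns to the route at 21.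

**Step 9.** What may go wrong is O-acylation of the lithium enolate instead of C-acylation, or proton transfer that converts the kinetic alpha' enolate into the gamma dienolate before it is acylated.

Fallback, from 17 and 7 back to 19, by aldol addition and oxidation: 17 is reduced with LiAlH(Ot-Bu)3 in THF at −78 °C to (E)-3-{3-(benzyloxy)-4-[4-(benzyloxy)benzyl]phenyl}prop-2-enal F3. Enolate 18, made from 7 as in step 9 but with 1.1 equiv, adds 1,2 to F3 at −78 °C to give (1E,6E)-1-{3-(benzyloxy)-4-[4-(benzyloxy)benzyl]phenyl}-4-[4-(benzyloxy)benzyl]-9-[4-(benzyloxy)phenyl]-3-hydroxy-7-methoxynona-1,6-dien-5-one F4 as a mixture of diastereomers. Dess–Martin periodinane with NaHCO3 in CH2Cl2 oxidizes F4 to 19.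

**Step 2.** What may go wrong is deprotonation at the internal methylene instead of the methyl group, or a second alkylation of the product. Either would give isomeric or over-benzylated diketones that are hard to separate from 6.

Fallback, from 1 back to 6, replacing steps 1 and 2: 1 is condensed at both methyl groups with 4-(benzyloxy)benzaldehyde (2 equiv) as its boron complex (B2O3, tributyl borate, n-BuNH2, EtOAc, 70 °C; dilute HCl) to give (1E,6E)-1,7-bis[4-(benzyloxy)phenyl]hepta-1,6-diene-3,5-dione F5. Homogeneous hydrogenation with H2 and RhCl(PPh3)3 in benzene–ethanol saturates both alkenes without touching the benzyl ethers and gives 6.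

**Step 11.** What may go wrong is incomplete hydrogenolysis. The partly deprotected polyphenols may precipitate or bind to the catalyst before all four benzyl ethers are gone; prolonged forcing risks ring saturation.

Fallback, from 21 back to 22, in two separate operations: diimide reduction (TsNHNH2, NaOAc, THF–H2O, reflux) saturates the stilbene to 2,4-bis[4-(benzyloxy)benzyl]-3-{2-[3-(benzyloxy)-4-(4-(benzyloxy)benzyl)phenyl]ethyl}-5-methoxyphenol F6. BCl3 with pentamethylbenzene in CH2Cl2 at −78 °C then cleaves the four benzyl ethers, the scavenger taking up the benzyl cations, while the aryl methyl ether survives at that temperature; this gives 22.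

## Further compounds

F1 | step 10 | 3-[4-(benzyloxy)benzyl]-6-{2-[4-(benzyloxy)phenyl]ethyl}-2-{(E)-2-[3-(benzyloxy)-4-(4-(benzyloxy)benzyl)phenyl]ethenyl}-4H-pyran-4-one | O=c1cc(CCc2ccc(OCc3ccccc3)cc2)oc(/C=C/c2ccc(Cc3ccc(OCc4ccccc4)cc3)c(OCc3ccccc3)c2)c1Cc1ccc(OCc2ccccc2)cc1
F2 | step 10 | 4,6-bis[4-(benzyloxy)benzyl]-5-{(E)-2-[3-(benzyloxy)-4-(4-(benzyloxy)benzyl)phenyl]ethenyl}benzene-1,3-diol | Oc1cc(O)c(Cc2ccc(OCc3ccccc3)cc2)c(/C=C/c2ccc(Cc3ccc(OCc4ccccc4)cc3)c(OCc3ccccc3)c2)c1Cc1ccc(OCc2ccccc2)cc1
F3 | step 9 | (E)-3-{3-(benzyloxy)-4-[4-(benzyloxy)benzyl]phenyl}prop-2-enal | O=C/C=C/c1ccc(Cc2ccc(OCc3ccccc3)cc2)c(OCc2ccccc2)c1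
F4 | step 9 | (1E,6E)-1-{3-(benzyloxy)-4-[4-(benzyloxy)benzyl]phenyl}-4-[4-(benzyloxy)benzyl]-9-[4-(benzyloxy)phenyl]-3-hydroxy-7-methoxynona-1,6-dien-5-one (mixture of diastereomers) | CO/C(CCc1ccc(OCc2ccccc2)cc1)=C/C(=O)C(Cc1ccc(OCc2ccccc2)cc1)C(O)/C=C/c1ccc(Cc2ccc(OCc3ccccc3)cc2)c(OCc2ccccc2)c1
F5 | step 2 | (1E,6E)-1,7-bis[4-(benzyloxy)phenyl]hepta-1,6-diene-3,5-dione | O=C(/C=C/c1ccc(OCc2ccccc2)cc1)CC(=O)/C=C/c1ccc(OCc2ccccc2)cc1
F6 | step 11 | 2,4-bis[4-(benzyloxy)benzyl]-3-{2-[3-(benzyloxy)-4-(4-(benzyloxy)benzyl)phenyl]ethyl}-5-methoxyphenol | COc1cc(O)c(Cc2ccc(OCc3ccccc3)cc2)c(CCc2ccc(Cc3ccc(OCc4ccccc4)cc3)c(OCc3ccccc3)c2)c1Cc1ccc(OCc2ccccc2)cc1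
A1 | alternative 1 | 3-[4-(benzyloxy)benzoyl]-6-{2-[3-(benzyloxy)-2,6-bis(4-(benzyloxy)benzyl)-5-methoxyphenyl]ethyl}-2H-pyran-2-one | COc1cc(OCc2ccccc2)c(Cc2ccc(OCc3ccccc3)cc2)c(CCc2ccc(C(=O)c3ccc(OCc4ccccc4)cc3)c(=O)o2)c1Cc1ccc(OCc2ccccc2)cc1
A2 | alternative 1 | 1,1-dimethoxyethene | C=C(OC)OC
A3 | alternative 1 | [4-(benzyloxy)phenyl](4-{2-[3-(benzyloxy)-2,6-bis(4-(benzyloxy)benzyl)-5-methoxyphenyl]ethyl}-2-methoxyphenyl)methanone | COc1cc(CCc2c(Cc3ccc(OCc4ccccc4)cc3)c(OC)cc(OCc3ccccc3)c2Cc2ccc(OCc3ccccc3)cc2)ccc1C(=O)c1ccc(OCc2ccccc2)cc1
A4 | alternative 2 | {4-(benzyloxy)-2-{2-[3-(benzyloxy)-4-(4-(benzyloxy)benzyl)phenyl]ethyl}-6-methoxy-1,3-phenylene}bis(methylene) dimethyl bis(carbonate) | COC(=O)OCc1c(OC)cc(OCc2ccccc2)c(COC(=O)OC)c1CCc1ccc(Cc2ccc(OCc3ccccc3)cc2)c(OCc2ccccc2)c1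
A5 | alternative 2 | 4-(benzyloxy)phenylboronic acid | OB(O)c1ccc(OCc2ccccc2)cc1
A6 | alternative 2 | 1-(benzyloxy)-2,4-bis[4-(benzyloxy)benzyl]-3-{2-[3-(benzyloxy)-4-(4-(benzyloxy)benzyl)phenyl]ethyl}-5-methoxybenzene (penta-O-benzyl target) | COc1cc(OCc2ccccc2)c(Cc2ccc(OCc3ccccc3)cc2)c(CCc2ccc(Cc3ccc(OCc4ccccc4)cc3)c(OCc3ccccc3)c2)c1Cc1ccc(OCc2ccccc2)cc1
A7 | alternative 3 | (2Z,4E)-1-[4-(benzyloxy)phenyl]-7-{3-(benzyloxy)-2,6-bis[4-(benzyloxy)benzyl]-5-methoxyphenyl}-3-[(tert-butyldimethylsilyl)oxy]hepta-2,4-diene | COc1cc(OCc2ccccc2)c(Cc2ccc(OCc3ccccc3)cc2)c(CC/C=C/C(O[Si](C)(C)C(C)(C)C)=C/Cc2ccc(OCc3ccccc3)cc2)c1Cc1ccc(OCc2ccccc2)cc1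
A8 | alternative 3 | (E)-1,2-bis(phenylsulfonyl)ethene | O=S(=O)(/C=C/S(=O)(=O)c1ccccc1)c1ccccc1
A9 | alternative 3 | tert-butyldimethylsilyl ether at C3' of the tetra-O-benzyl target | CC(C)(C)[Si](C)(C)Oc1cc(CCc2c(Cc3ccc(OCc4ccccc4)cc3)c(OC)cc(OCc3ccccc3)c2Cc2ccc(OCc3ccccc3)cc2)ccc1Cc1ccc(OCc2ccccc2)cc1
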